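The plan rests on cutting ring A of irigenin at C7–C8 and C4a–C5. This exposes its 1,3,5-oxygenation: C5–C6(OMe)–C7 is a methoxymalonyl unit, whereas C8, C8a and C4a are the methyl carbon, C2 and C3 of a 4-pyranone that already is ring C and carries ring B. The key step joins both pieces by two C-acylations and tautomerisation, a three-plus-three benzannulation that delivers ring A with its two free hydroxyl groups and the C6 methoxy group in one operation. Its precursor is a 5-aryl-2-methyl-4H-pyran-4-one, aryl being 3-O-protected 3-hydroxy-4,5-dimethoxyphenyl, assembled by Suzuki–Miyaura coupling of a kojic acid-derived triflate.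

Key step: step 9

Remarks on the design
- **Atom map.** Pyranone O1, C6, C5, C4, C3, C2 and the methyl carbon become chromone O1, C2, C3, C4, C4a, C8a and C8. Chromone numbering is used for these atoms from here on. The target has no stereocentre.
- **Protecting group.** The 3'-OH is masked as a methoxymethyl (MOM) ether and not as a benzyl ether. An iridium borylation catalyst would also attack the unhindered meta and para C–H bonds of a benzyl phenyl ring. Hydrogenolysis at the end would also put the C2=C3 bond of the isoflavone at risk. The MOM acetal is inert to borylation, cross-coupling and amide base, and it leaves with mild acid.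
- **Malonyl partner.** The central C–H of a dialkyl methoxymalonate is several pK units more acidic than the pyranone methyl group. The lithiated pyranone would therefore only be protonated, and the resulting malonate enolate is no acylating agent. The same C3 unit is used instead as its bis(2,4,6-trichlorophenyl) ester, whose enolate collapses to a ketene, so deprotonation becomes the activation.
- **Regiochemistry.** This ester releases no alkoxide. That matters because opening of the pyranone would allow re-closure through the other ortho oxygen and move the methoxy group to C8.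

Step 1
Reactants: 1 kojic acid
Product: 2 chlorokojic acid (2-(chloromethyl)-5-hydroxy-4H-pyran-4-one)
Conditions: SOCl2 (neat), rt
Reagents that add atoms: thionyl chloride, O=S(Cl)Cl
Why: Deoxychlorination of the primary alcohol through its chlorosulfite is the standard entry into kojic acid chemistry, and the enolic 5-OH, which cannot be displaced, stays free.

Step 2
Reactants: 2 chlorokojic acid
Product: 3 allomaltol (5-hydroxy-2-methyl-4H-pyran-4-one)
Conditions: Zn dust, conc. HCl, H2O, 70 °C
Reagents that add atoms: none
Why: Reductive dehalogenation with zinc in acid works because the C–Cl bond is that of a vinylogous alpha-chloro ketone, and the pyranone ring is not reduced under these conditions.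

Step 3
Reactants: 3 allomaltol
Product: 4 6-methyl-4-oxo-4H-pyran-3-yl trifluoromethanesulfonate
Conditions: Tf2O, pyridine, CH2Cl2, 0 °C
Reagents that add atoms: triflic anhydride, O=S(=O)(OS(=O)(=O)C(F)(F)F)C(F)(F)F
Why: O-sulfonylation of the only hydroxyl group, an acidic enol, gives an enol triflate of the type routinely made from 5-hydroxy-4-pyranones for cross-coupling.

Step 4
Reactants: 5 2,3-dimethoxyphenol
Product: 6 1,2-dimethoxy-3-(methoxymethoxy)benzene
Conditions: MOMCl, iPr2NEt, CH2Cl2, 0 °C to rt
Reagents that add atoms: chloromethyl methyl ether, COCCl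
Why: O-alkylation of the phenol with the highly reactive alpha-chloro ether (MOM protection) is a routine Williamson-type reaction with no competing site.

Step 5
Reactants: 6 1,2-dimethoxy-3-(methoxymethoxy)benzene
Product: 7 2-[3,4-dimethoxy-5-(methoxymethoxy)phenyl]-4,4,5,5-tetramethyl-1,3,2-dioxaborolane
Conditions: [Ir(OMe)(cod)]2 (cat.), 4,4'-di-tert-butyl-2,2'-bipyridine (cat.), B2pin2 (1.0 equiv), THF, 80 °C
Reagents that add atoms: bis(pinacolato)diboron, CC1(C)OB(OC1(C)C)B1OC(C)(C)C(C)(C)O1
Why: Iridium-catalysed aromatic C–H borylation is governed by sterics, and C5–H is the only ring C–H bond of 6 without an ortho substituent, while the acetal offers no aromatic C–H bond that could compete.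

Step 6
Reactants: 4 6-methyl-4-oxo-4H-pyran-3-yl trifluoromethanesulfonate; 7 aryl pinacol boronate
Product: 8 5-[3,4-dimethoxy-5-(methoxymethoxy)phenyl]-2-methyl-4H-pyran-4-one
Conditions: PdCl2(dppf) (cat.), K3PO4, dioxane/H2O (10:1), 80 °C
Reagents that add atoms: none
Why: In this Suzuki–Miyaura coupling zerovalent palladium inserts readily into the C–O bond of the electron-poor 4-oxopyranyl triflate, a substrate class known from kojic acid derivatives, and the phosphate-activated boronate transfers ring B.

Step 7
Reactants: 9 dimethyl 2-methoxymalonate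
Product: 10 2-methoxymalonic acid
Conditions: NaOH (2.2 equiv), H2O, rt; HCl to pH 1, EtOAc extraction
Reagents that add atoms: sodium hydroxide, [Na+].[OH-]
Why: Saponification of both unhindered methyl esters at room temperature is routine, and cold acidification avoids decarboxylation of the diacid.

Step 8
Reactants: 10 2-methoxymalonic acid
Product: 11 bis(2,4,6-trichlorophenyl) 2-methoxymalonate
Conditions: 2,4,6-trichlorophenol (2.0 equiv), POCl3, 95 °C
Reagents that add atoms: 2,4,6-trichlorophenol, Oc1c(Cl)cc(Cl)cc1Cl
Why: Dehydrative esterification with phosphoryl chloride is the standard preparation of bis(2,4,6-trichlorophenyl) esters from 2-substituted malonic acids, and its acidic medium keeps the active ester from enolising.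

Step 9
Reactants: 8 5-[3,4-dimethoxy-5-(methoxymethoxy)phenyl]-2-methyl-4H-pyran-4-one; 11 bis(2,4,6-trichlorophenyl) 2-methoxymalonate
Product: 15 3'-O-(methoxymethyl)irigenin, via lithium dienolate 12 (not isolated), via aryloxycarbonyl ketene 13 (not isolated), via acyclic keto ester 14 (not isolated)
Conditions: LiN(SiMe3)2 (2.1 equiv), THF (dilute), −78 °C; 11 (1.1 equiv), −78 to 0 °C; LiN(SiMe3)2 (2.0 equiv), 0 °C to rt; AcOH
Reagents that add atoms: none
Why: Proposed new method: LiN(SiMe3)2 deprotonates 8 at its C-methyl group, which has the acidity of a vinylogous methyl ketone, to give dienolate 12, while the second equivalent converts the far more acidic 11 into its enolate, which expels trichlorophenoxide (E1cB) to give ketene 13; the CH2 terminus of 12 adds to the ketene carbon and makes C7–C8 without releasing a proton. The later portion of base deprotonates 14 at C8, the charge spreads over C8a onto C4a, C4a adds to the C5 acyl carbon with loss of the second trichlorophenoxide (C4a–C5), and tautomerisation of the cyclic trione to the C5,C7-diphenol aromatises ring A and makes the sequence irreversible. The closest known reaction types are the cyclocondensation of bis(2,4,6-trichlorophenyl) malonates with 1,3-dinucleophiles, the ester acylation of laterally lithiated 2-methyl-4-pyranones and the biomimetic Claisen cyclisation of 3,5,7-triketo esters to acylphloroglucinols, but a methylpyranone has not served as the C,C-dinucleophile. Ring A closes in the favoured 6-(enolendo)-exo-trig mode, and no stereocentre remains in 15 because the transient centre at C6 of 14 becomes an aromatic carbon. Chemoselectivity among the polyketide cyclisation modes is secured by the pyranone itself, since O1 is tied up so that lactonisation to a 2-pyranone is impossible, and aldol attack of C6 on C4 would need a bridgehead alkene. The methoxy group ends at C6 and not at C8 because the mirror symmetry of 11 makes both acyl carbons and both orders of bond formation equivalent, and because the O1–C8a bond stays intact when only weakly nucleophilic trichlorophenoxide and no alkoxide is released.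

Step 10
Reactants: 15 3'-O-(methoxymethyl)irigenin
Product: 16 irigenin
Conditions: HCl (cat.), MeOH, 50 °C
Reagents that add atoms: none
Why: Acid-catalysed acetal exchange (MOM cleavage) frees the 3'-OH under conditions that leave the aryl methyl ethers and the pyranone ring untouched and are far too mild for a Wessely–Moser-type ring opening.

Compound list
1 | kojic acid, 5-hydroxy-2-(hydroxymethyl)-4H-pyran-4-one | OCc1cc(=O)c(O)co1 | starting material
2 | chlorokojic acid, 2-(chloromethyl)-5-hydroxy-4H-pyran-4-one | ClCc1cc(=O)c(O)co1 | intermediate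
3 | allomaltol, 5-hydroxy-2-methyl-4H-pyran-4-one | Cc1cc(=O)c(O)co1 | intermediate
4 | 6-methyl-4-oxo-4H-pyran-3-yl trifluoromethanesulfonate | Cc1cc(=O)c(OS(=O)(=O)C(F)(F)F)co1 | intermediate
5 | 2,3-dimethoxyphenol | COc1cccc(O)c1OC | starting material
6 | 1,2-dimethoxy-3-(methoxymethoxy)benzene | COCOc1cccc(OC)c1OC | intermediate
7 | 2-[3,4-dimethoxy-5-(methoxymethoxy)phenyl]-4,4,5,5-tetramethyl-1,3,2-dioxaborolane | COCOc1cc(B2OC(C)(C)C(C)(C)O2)cc(OC)c1OC | intermediate
8 | 5-[3,4-dimethoxy-5-(methoxymethoxy)phenyl]-2-methyl-4H-pyran-4-one | Cc1cc(=O)c(-c2cc(OC)c(OC)c(OCOC)c2)co1 | intermediate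
9 | dimethyl 2-methoxymalonate | COC(C(=O)OC)C(=O)OC | starting material
10 | 2-methoxymalonic acid | COC(C(=O)O)C(=O)O | intermediate
11 | bis(2,4,6-trichlorophenyl) 2-methoxymalonate | COC(C(=O)Oc1c(Cl)cc(Cl)cc1Cl)C(=O)Oc1c(Cl)cc(Cl)cc1Cl | intermediate
12 | lithium 3-[3,4-dimethoxy-5-(methoxymethoxy)phenyl]-6-methylidene-6H-pyran-4-olate (lithium dienolate of 8, not isolated) | [Li+].C=C1C=C([O-])C(=CO1)c1cc(OC)c(OC)c(OCOC)c1 | intermediate
13 | 2,4,6-trichlorophenyl 2-methoxy-3-oxoprop-2-enoate (aryloxycarbonyl methoxy ketene, not isolated) | COC(=C=O)C(=O)Oc1c(Cl)cc(Cl)cc1Cl | intermediate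
14 | 2,4,6-trichlorophenyl 4-{5-[3,4-dimethoxy-5-(methoxymethoxy)phenyl]-4-oxo-4H-pyran-2-yl}-2-methoxy-3-oxobutanoate (racemic, present as its lithium enolate, not isolated) | COC(C(=O)Oc1c(Cl)cc(Cl)cc1Cl)C(=O)Cc1cc(=O)c(-c2cc(OC)c(OC)c(OCOC)c2)co1 | intermediate
15 | 3'-O-(methoxymethyl)irigenin, 5,7-dihydroxy-6-methoxy-3-[3,4-dimethoxy-5-(methoxymethoxy)phenyl]-4H-chromen-4-one | COCOc1cc(-c2coc3cc(O)c(OC)c(O)c3c2=O)cc(OC)c1OC | intermediate
16 | irigenin, 5,7-dihydroxy-3-(3-hydroxy-4,5-dimethoxyphenyl)-6-methoxy-4H-chromen-4-one | COc1cc(-c2coc3cc(O)c(OC)c(O)c3c2=O)cc(O)c1OC | target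

Total step count: 10. Longest linear sequence: 6 steps (1, 2, 3, 6, 9, 10).

Steps most likely to fail

**Step 9 (bears the label "Proposed new method:").** Proton exchange between the two anions, self-reaction of the ketene, or too slow an attack of the weakly nucleophilic C4a may outrun ring formation. The fallback is the known deoxybenzoin route. It sets out from 7 and comes back to the route at 16.
- Palladium-catalysed coupling of 7 with ethyl bromoacetate (Pd(OAc)2, P(o-tol)3, K3PO4, THF/H2O) should give ethyl 2-[3,4-dimethoxy-5-(methoxymethoxy)phenyl]acetate F1.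
- LiOH should then give 2-[3,4-dimethoxy-5-(methoxymethoxy)phenyl]acetic acid F2.
- Friedel–Crafts acylation of purchased 2-methoxybenzene-1,3,5-triol with F2 in BF3·OEt2 at 80 °C, during which the acetal falls off, should give the deoxybenzoin 2-(3-hydroxy-4,5-dimethoxyphenyl)-1-(2,4,6-trihydroxy-3-methoxyphenyl)ethan-1-one F3.
- DMF and MeSO2Cl in the same medium add C2 and close ring C.
- Either ortho hydroxyl group can close, so 5,7-dihydroxy-3-(3-hydroxy-4,5-dimethoxyphenyl)-8-methoxy-4H-chromen-4-one F4 is expected beside 16. Warm dilute alkali (K2CO3, aqueous EtOH) should convert F4 into the more stable 16 by ring opening and re-closure of the Wessely–Moser type.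

**Step 8.** Thermal decarboxylation of 10 in hot POCl3 may outrun the double esterification. The fallback avoids the free diacid. It sets out from 9 and comes back at 15.
- One equivalent of KOH in MeOH, then acid, should give methyl hydrogen 2-methoxymalonate F5.
- Oxalyl chloride with catalytic DMF should give methyl 3-chloro-2-methoxy-3-oxopropanoate F6, which takes the place of 11 under the conditions of step 9.
- LiN(SiMe3)2 turns F6 into methoxy(methoxycarbonyl)ketene F7.
- Dienolate 12 traps the ketene to give methyl 4-{5-[3,4-dimethoxy-5-(methoxymethoxy)phenyl]-4-oxo-4H-pyran-2-yl}-2-methoxy-3-oxobutanoate F8.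
- The ring closes on the methyl ester with loss of methoxide, which forms only in this last, irreversible event.

**Step 6.** Base-induced S–O cleavage of the triflate or opening of the pyranone ring by aqueous base may compete with transmetalation. The fallback builds ring C on ring B instead of coupling the two rings. It sets out from 7, through ester F1 made as described under step 9, and comes back at 8.
- Claisen condensation of F1 with the lithium enolate of acetone (LiN(iPr)2, THF, −78 °C) should give 1-[3,4-dimethoxy-5-(methoxymethoxy)phenyl]pentane-2,4-dione F9.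
- Its dianion (LiN(iPr)2, 2.2 equiv, 0 °C) should carry the second charge at the more acidic benzylic carbon. Formylation there with methyl formate should give 2-[3,4-dimethoxy-5-(methoxymethoxy)phenyl]-3,5-dioxohexanal F10.
- Mild acid (pyridinium p-toluenesulfonate, toluene, 60 °C) should cyclodehydrate F10 to 8, the classical 1,3,5-tricarbonyl route to 4-pyranones.

Further compounds
F1 | step 9 | ethyl 2-[3,4-dimethoxy-5-(methoxymethoxy)phenyl]acetate | CCOC(=O)Cc1cc(OC)c(OC)c(OCOC)c1
F2 | step 9 | 2-[3,4-dimethoxy-5-(methoxymethoxy)phenyl]acetic acid | OC(=O)Cc1cc(OC)c(OC)c(OCOC)c1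
F3 | step 9 | 2-(3-hydroxy-4,5-dimethoxyphenyl)-1-(2,4,6-trihydroxy-3-methoxyphenyl)ethan-1-one | COc1cc(CC(=O)c2c(O)cc(O)c(OC)c2O)cc(O)c1OC
F4 | step 9 | 5,7-dihydroxy-3-(3-hydroxy-4,5-dimethoxyphenyl)-8-methoxy-4H-chromen-4-one | COc1cc(-c2coc3c(OC)c(O)cc(O)c3c2=O)cc(O)c1OC
F5 | step 8 | methyl hydrogen 2-methoxymalonate (racemic) | COC(C(=O)O)C(=O)OC
F6 | step 8 | methyl 3-chloro-2-methoxy-3-oxopropanoate (racemic) | COC(C(=O)Cl)C(=O)OC
F7 | step 8 | methoxy(methoxycarbonyl)ketene, methyl 2-methoxy-3-oxoprop-2-enoate | COC(=C=O)C(=O)OC
F8 | step 8 | methyl 4-{5-[3,4-dimethoxy-5-(methoxymethoxy)phenyl]-4-oxo-4H-pyran-2-yl}-2-methoxy-3-oxobutanoate (racemic, as its enolate) | COC(C(=O)OC)C(=O)Cc1cc(=O)c(-c2cc(OC)c(OC)c(OCOC)c2)co1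
F9 | step 6 | 1-[3,4-dimethoxy-5-(methoxymethoxy)phenyl]pentane-2,4-dione | CC(=O)CC(=O)Cc1cc(OC)c(OC)c(OCOC)c1
F10 | step 6 | 2-[3,4-dimethoxy-5-(methoxymethoxy)phenyl]-3,5-dioxohexanal (enolised, no defined stereocentre) | CC(=O)CC(=O)C(C=O)c1cc(OC)c(OC)c(OCOC)c1
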